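The 14-membered carbocycle is disconnected at C4–C5 (numbering below), between the methyl carbinol carbon beside the lactone C3–O and the ring methylene leading to C7. A SmI2 Barbier macrocyclisation of an open-chain ω-iodo α-silyloxy methyl ketone forms this bond, closes the ring and sets the fully substituted C4 carbinol under Felkin–Anh control by the neighbouring C3 stereocentre, the feature the step exploits. The precursor is joined by Negishi coupling at C12–C13 from an (R)-carvone-derived iodo ketone (C1–C4, C13–C18; C1, C3 and the ketone from the chiral pool) and an alkenyl iodide built on (S)-α-hydroxy-γ-butyrolactone (C7). Lactone closure, C15 equilibration and 11,12-epoxidation follow.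

Key step: step 13

Remark on numbering (cembrane): C1 = ring CH bearing the CH(CH3)–C(=O) arm (C15, C16; methyl C17); C2 = CH2; C3 = lactone CH–O; C4 = C(CH3)(OH) (methyl C18); C5, C6 = CH2; C7 = CH(OH); C8 = C(=CH2) (C19); C9, C10 = CH2; C11, C12 = epoxide CH and C(CH3) (methyl C20); C13, C14 = CH2. TBS = tert-butyldimethylsilyl.

Remark (assumption): the hydroboration in step 2 is not expected to distinguish the faces of the isopropenyl group. Compounds 3–8 and 19–25 are therefore carried as pairs of C15 epimers (written without configuration at that carbon), and C15 is set by equilibration in step 16. The L-fructose-derived epoxidation ketone is taken as purchasable.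

Step 1
Reactants: 1 (R)-(−)-carvone
Product: 2 (1R,5R)-cis-carveol
Conditions: NaBH4, CeCl3·7H2O, MeOH, −78 → 0 °C
Reagents that add atoms: none
Why: Luche reduction, in which CeCl3-promoted 1,2-addition of hydride from the axial direction should give the equatorial alcohol cis to the isopropenyl group, setting the future C3 configuration (R) relative to the carvone centre (future C1).

Step 2
Reactants: 2 (1R,5R)-cis-carveol
Product: 4 (1R,5R)-5-(1-hydroxypropan-2-yl)-2-methylcyclohex-2-en-1-ol (both C15 epimers), via bis-9-BBN adduct 3 (not isolated)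
Conditions: 9-BBN (2.3 equiv), THF, 0 → 23 °C; then NaOH, H2O2, 0 °C
Reagents that add atoms: hydrogen peroxide, OO
Why: Hydroboration–oxidation, in which 9-BBN first converts the hydroxyl into a borinate and then adds anti-Markovnikov to the 1,1-disubstituted isopropenyl alkene much faster than to the trisubstituted ring alkene; no facial control at C15 is expected.

Step 3
Reactants: 4 diol
Product: 5 (1R,5R)-1-(tert-butyldimethylsilyloxy)-5-[1-(tert-butyldimethylsilyloxy)propan-2-yl]-2-methylcyclohex-2-ene
Conditions: TBSOTf, 2,6-lutidine, CH2Cl2, −78 → 0 °C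
Reagents that add atoms: tert-butyldimethylsilyl triflate, CC(C)(C)[Si](C)(C)OS(=O)(=O)C(F)(F)F
Why: Silyl ether formation protects both hydroxyls, and the bulky, poorly coordinating TBS group on the future O3 is chosen to enforce non-chelation (Felkin–Anh) control in the key step.

Step 4
Reactants: 5 bis-TBS ether
Product: 7 (3R,5R)-3,7-bis(tert-butyldimethylsilyloxy)-5-(2-hydroxyethyl)-6-methylheptan-2-one, via keto aldehyde 6 (not isolated)
Conditions: O3, CH2Cl2, −78 °C; PPh3, −78 → 23 °C; then EtOH, NaBH4, −78 °C
Reagents that add atoms: ozone, [O-][O+]=O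
Why: Ozonolysis of the only remaining (ring) alkene should unveil the C4 methyl ketone and the C13 aldehyde, and borohydride at −78 °C should reduce the aldehyde chemoselectively beside the hindered α-silyloxy ketone, leaving C3 untouched.

Step 5
Reactants: 7 hydroxy ketone
Product: 8 (3R,5S)-3,7-bis(tert-butyldimethylsilyloxy)-5-(2-iodoethyl)-6-methylheptan-2-one
Conditions: I2, PPh3, imidazole, CH2Cl2, 0 °C
Reagents that add atoms: iodine, II
Why: Appel iodination of the primary alcohol proceeds under near-neutral conditions that should not epimerise the α-silyloxy ketone (the C5 descriptor changes only through priority).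

Step 6
Reactants: 9 (S)-3-hydroxydihydrofuran-2(3H)-one
Product: 10 (S)-3-(tert-butyldimethylsilyloxy)dihydrofuran-2(3H)-one
Conditions: TBSCl, imidazole, DMF, 23 °C
Reagents that add atoms: tert-butyldimethylsilyl chloride, CC(C)(C)[Si](C)(C)Cl
Why: Standard silylation of the secondary hydroxyl of the chiral-pool lactone, whose stereocentre becomes C7 (S).

Step 7
Reactants: 11 pent-3-yn-1-ol
Product: 12 5-iodopent-2-yne
Conditions: I2, PPh3, imidazole, CH2Cl2, 0 → 23 °C
Reagents that add atoms: iodine, II
Why: Appel iodination of a primary homopropargylic alcohol.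

Step 8
Reactants: 12 5-iodopent-2-yne; 10 silyloxy lactone
Product: 14 (3S)-3-(tert-butyldimethylsilyloxy)-1-hydroxynon-7-yn-4-one, via pent-3-yn-1-yllithium 13 (not isolated)
Conditions: 12, t-BuLi (2.1 equiv), Et2O/pentane, −78 °C; then 10, THF, −78 °C; aq. NH4Cl
Reagents that add atoms: none
Why: Iodine–lithium exchange followed by single addition of the alkyllithium to the lactone (the tetrahedral intermediate persists at −78 °C) should give the γ-hydroxy ketone and form C8–C9 without touching C7.

Step 9
Reactants: 14 hydroxy ketone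
Product: 15 (3S)-3-(tert-butyldimethylsilyloxy)-4-methylidenenon-7-yn-1-ol
Conditions: Cp2TiMe2 (3 equiv), toluene/THF, 70 °C, dark
Reagents that add atoms: dimethyltitanocene Cp2TiMe2, C[Ti](C)(C1C=CC=C1)C1C=CC=C1
Why: Carbonyl methylenation by the non-basic titanium methylidene installs the C8 exocyclic methylene without α-epimerisation at C7 and without the base-induced silyl migration to the free primary hydroxyl that a phosphorus ylide could cause.

Step 10
Reactants: 15 enyne alcohol
Product: 17 (3S,7E)-3-(tert-butyldimethylsilyloxy)-8-iodo-4-methylidenenon-7-en-1-ol, via alkenylzirconocene chloride 16 (not isolated)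
Conditions: Cp2Zr(H)Cl (3 equiv), THF, 23 → 40 °C; then I2 (1.0 equiv), −78 °C
Reagents that add atoms: iodine, II
Why: Hydrozirconation–iodination, in which syn addition of Zr–H places zirconium on the less hindered methyl-bearing alkyne carbon (equilibrated by excess reagent) and iodinolysis with retention should give the (E)-2-iodo-2-alkene; the hindered 1,1-disubstituted alkene is expected to react far more slowly.

Step 11
Reactants: 17 iodo alkenol
Product: 18 tert-butyl{[(3S,7E)-1,8-diiodo-4-methylidenenon-7-en-3-yl]oxy}dimethylsilane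
Conditions: I2, PPh3, imidazole, CH2Cl2, 0 °C
Reagents that add atoms: iodine, II
Why: Appel iodination of the primary alcohol, to which the alkenyl iodide and the silyl ether are inert.

Step 12
Reactants: 8 iodo ketone; 18 diiodide
Product: 20 (1R,3R,7S,11E)-5-iodo-3,7,16-tris(tert-butyldimethylsilyloxy)-4,5-secocembra-8(19),11-dien-4-one, via alkylzinc iodide 19 (not isolated)
Conditions: 8, Zn dust (activated), LiCl, THF, 25 °C, solution decanted from zinc metal; then 18, PdCl2(dppf) (5 mol %), THF/NMP, 25 °C
Reagents that add atoms: none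
Why: Negishi coupling, in which zinc inserts into the sp3 C–I bond of 8 to give an alkylzinc iodide that does not add to ketones and couples with the alkenyl iodide of 18 with retention of the E geometry, while zerovalent palladium should leave the primary alkyl iodide of 18 untouched.

Step 13
Reactants: 20 seco iodo ketone
Product: 22 (1R,3R,4S,7S,11E)-3,7,16-tris(tert-butyldimethylsilyloxy)cembra-8(19),11-dien-4-ol, via alkylsamarium diiodide 21 (not isolated)
Conditions: SmI2 (3 equiv), NiI2 (3 mol %), THF, 0 → 23 °C, slow addition of 20 (final 2 mM); aq. NH4Cl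
Reagents that add atoms: none
Why: Intramolecular samarium Barbier reaction: SmI2 with catalytic NiI2 reduces the primary C5 iodide to an alkylsamarium species that adds to the C4 methyl ketone and forms C4–C5. The closest known reaction type is the SmI2-mediated Barbier cyclisation of ω-iodo ketones, applied here to a large ring. The 14-membered carbocycle closes by 14-exo-trig addition to the carbonyl under high dilution, helped by the two sp2 units (C8 methylene, C11=C12) that stiffen the chain. The new C4 stereocentre is controlled by C3: with the non-chelating silyloxy group anti to the incoming carbon and attack past the C3 hydrogen (Felkin–Anh polar model), the 3,4-anti (4S) carbinol should result. The step needs C–I reduction to outrun ketyl formation (which would expel the α-silyloxy group) and chelation to be absent; HMPA-free nickel-catalysed conditions and the bulky TBS ether are meant to secure both.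

Step 14
Reactants: 22 macrocyclic tris-silyl ether
Product: 23 (1R,3R,4S,7S,11E)-cembra-8(19),11-diene-3,4,7,16-tetrol
Conditions: TBAF, THF, 23 → 40 °C
Reagents that add atoms: none
Why: Fluoride-mediated desilylation removes all three TBS groups, so any O3-to-O4 silyl migration during step 13 is without consequence.

Step 15
Reactants: 23 tetraol
Product: 25 (1R,3R,4S,7S,11E)-4,7-dihydroxycembra-8(19),11-dien-16,3-olide (C15 epimers), via six-membered lactol 24 (not isolated)
Conditions: Cu(MeCN)4OTf (5 mol %), 2,2′-bipyridine, TEMPO, N-methylimidazole, MeCN, air, 23 °C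
Reagents that add atoms: none
Why: Copper/nitroxyl aerobic oxidative lactonisation, in which the unhindered primary C16 alcohol is oxidised selectively, the aldehyde is trapped by the C3 hydroxyl as the six-membered lactol and oxidised again to the δ-lactone, while the secondary C7 and tertiary C4 hydroxyls should not be oxidised by the TEMPO system.

Step 16
Reactants: 25 lactone epimers
Product: 26 (1R,3R,4S,7S,11E,15S)-4,7-dihydroxycembra-8(19),11-dien-16,3-olide
Conditions: DBU, toluene, 80 °C (minor epimer resubmitted)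
Reagents that add atoms: none
Why: Base-mediated epimerisation α to the lactone carbonyl under thermodynamic control should place the C15 methyl equatorial, trans to the C1–C14 bond, in the chair lactone whose C1 and C3 substituents (the macrocyclic bridge) are equatorial, giving the (15S) epimer.

Step 17
Reactants: 26 dienyl lactone
Product: 27 (1R,3R,4S,7S,11S,12S,15S)-11,12-epoxy-4,7-dihydroxycembr-8(19)-en-16,3-olide (target)
Conditions: L-fructose-derived Shi ketone (0.3 equiv), Oxone, K2CO3, Bu4NHSO4, MeCN/dimethoxymethane/aq. Na2B4O7–Na2EDTA buffer, 0 °C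
Reagents that add atoms: potassium peroxymonosulfate (Oxone), [K+].[O-]S(=O)(=O)OO
Why: Shi epoxidation, in which the chiral dioxirane should attack the electron-rich trisubstituted (E)-C11=C12 alkene in preference to the 1,1-disubstituted allylic C8 methylene and, by reagent control through the spiro transition state, deliver oxygen to the face that gives the (11S,12S) epoxide.

Compound list
1 | (R)-(−)-carvone | O=C1C(C)=CC[C@@H](C(C)=C)C1 | starting material
2 | (1R,5R)-cis-carveol | O[C@H]1C(C)=CC[C@@H](C(C)=C)C1 | intermediate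
3 | bis-9-BBN adduct of 2 (O-borinate and B-alkyl borane at C16) | C1CCC2CCCC1B2O[C@H]1C(C)=CC[C@@H](C(C)CB2C3CCCC2CCC3)C1 | intermediate (not isolated)
4 | (1R,5R)-5-(1-hydroxypropan-2-yl)-2-methylcyclohex-2-en-1-ol, C15 epimers | O[C@H]1C(C)=CC[C@@H](C(C)CO)C1 | intermediate
5 | (1R,5R)-1-(tert-butyldimethylsilyloxy)-5-[1-(tert-butyldimethylsilyloxy)propan-2-yl]-2-methylcyclohex-2-ene | CC(C)(C)[Si](C)(C)O[C@H]1C(C)=CC[C@@H](C(C)CO[Si](C)(C)C(C)(C)C)C1 | intermediate
6 | (3S,5R)-5-(tert-butyldimethylsilyloxy)-3-[1-(tert-butyldimethylsilyloxy)propan-2-yl]-6-oxoheptanal | CC(=O)[C@H](O[Si](C)(C)C(C)(C)C)C[C@@H](CC=O)C(C)CO[Si](C)(C)C(C)(C)C | intermediate (not isolated)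
7 | (3R,5R)-3,7-bis(tert-butyldimethylsilyloxy)-5-(2-hydroxyethyl)-6-methylheptan-2-one | CC(=O)[C@H](O[Si](C)(C)C(C)(C)C)C[C@@H](CCO)C(C)CO[Si](C)(C)C(C)(C)C | intermediate
8 | (3R,5S)-3,7-bis(tert-butyldimethylsilyloxy)-5-(2-iodoethyl)-6-methylheptan-2-one | CC(=O)[C@H](O[Si](C)(C)C(C)(C)C)C[C@@H](CCI)C(C)CO[Si](C)(C)C(C)(C)C | intermediate
9 | (S)-3-hydroxydihydrofuran-2(3H)-one | O[C@H]1CCOC1=O | starting material
10 | (S)-3-(tert-butyldimethylsilyloxy)dihydrofuran-2(3H)-one | CC(C)(C)[Si](C)(C)O[C@H]1CCOC1=O | intermediate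
11 | pent-3-yn-1-ol | CC#CCCO | starting material
12 | 5-iodopent-2-yne | CC#CCCI | intermediate
13 | pent-3-yn-1-yllithium | CC#CCC[Li] | intermediate (not isolated)
14 | (3S)-3-(tert-butyldimethylsilyloxy)-1-hydroxynon-7-yn-4-one | CC#CCCC(=O)[C@@H](O[Si](C)(C)C(C)(C)C)CCO | intermediate
15 | (3S)-3-(tert-butyldimethylsilyloxy)-4-methylidenenon-7-yn-1-ol | CC#CCCC(=C)[C@@H](O[Si](C)(C)C(C)(C)C)CCO | intermediate
16 | (E)-alkenylzirconocene chloride from 15 (zirconium on the methyl-bearing carbon, hydroxyl as zirconium alkoxide) | C/C(=C\CCC(=C)[C@@H](O[Si](C)(C)C(C)(C)C)CCO[Zr](Cl)(C1C=CC=C1)C1C=CC=C1)[Zr](Cl)(C1C=CC=C1)C1C=CC=C1 | intermediate (not isolated)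
17 | (3S,7E)-3-(tert-butyldimethylsilyloxy)-8-iodo-4-methylidenenon-7-en-1-ol | C/C(I)=C\CCC(=C)[C@@H](O[Si](C)(C)C(C)(C)C)CCO | intermediate
18 | tert-butyl{[(3S,7E)-1,8-diiodo-4-methylidenenon-7-en-3-yl]oxy}dimethylsilane | C/C(I)=C\CCC(=C)[C@@H](O[Si](C)(C)C(C)(C)C)CCI | intermediate
19 | alkylzinc iodide from 8 (zinc on C13) | CC(=O)[C@H](O[Si](C)(C)C(C)(C)C)C[C@@H](CC[Zn]I)C(C)CO[Si](C)(C)C(C)(C)C | intermediate (not isolated)
20 | (1R,3R,7S,11E)-5-iodo-3,7,16-tris(tert-butyldimethylsilyloxy)-4,5-secocembra-8(19),11-dien-4-one | CC(=O)[C@H](O[Si](C)(C)C(C)(C)C)C[C@@H](CC/C(C)=C/CCC(=C)[C@@H](O[Si](C)(C)C(C)(C)C)CCI)C(C)CO[Si](C)(C)C(C)(C)C | intermediate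
21 | C5 alkylsamarium diiodide from 20 | CC(=O)[C@H](O[Si](C)(C)C(C)(C)C)C[C@@H](CC/C(C)=C/CCC(=C)[C@@H](O[Si](C)(C)C(C)(C)C)CC[Sm](I)I)C(C)CO[Si](C)(C)C(C)(C)C | intermediate (not isolated)
22 | (1R,3R,4S,7S,11E)-3,7,16-tris(tert-butyldimethylsilyloxy)cembra-8(19),11-dien-4-ol | C=C1CC/C=C(C)/CC[C@@H](C(C)CO[Si](C)(C)C(C)(C)C)C[C@@H](O[Si](C)(C)C(C)(C)C)[C@@](C)(O)CC[C@@H]1O[Si](C)(C)C(C)(C)C | intermediate
23 | (1R,3R,4S,7S,11E)-cembra-8(19),11-diene-3,4,7,16-tetrol | C=C1CC/C=C(C)/CC[C@@H](C(C)CO)C[C@@H](O)[C@@](C)(O)CC[C@@H]1O | intermediate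
24 | six-membered lactol (C16 hemiacetal to O3) of 23 | C=C1CC/C=C(C)/CC[C@@H]2C[C@@H](OC(O)C2C)[C@@](C)(O)CC[C@@H]1O | intermediate (not isolated)
25 | (1R,3R,4S,7S,11E)-4,7-dihydroxycembra-8(19),11-dien-16,3-olide, C15 epimers | C=C1CC/C=C(C)/CC[C@@H]2C[C@@H](OC(=O)C2C)[C@@](C)(O)CC[C@@H]1O | intermediate
26 | (1R,3R,4S,7S,11E,15S)-4,7-dihydroxycembra-8(19),11-dien-16,3-olide | C=C1CC/C=C(C)/CC[C@@H]2C[C@@H](OC(=O)[C@H]2C)[C@@](C)(O)CC[C@@H]1O | intermediate
27 | (1R,3R,4S,7S,11S,12S,15S)-11,12-epoxy-4,7-dihydroxycembr-8(19)-en-16,3-olide | C=C1CC[C@@H]2O[C@@]2(C)CC[C@@H]2C[C@@H](OC(=O)[C@H]2C)[C@@](C)(O)CC[C@@H]1O | target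

Total step count: 17
Longest linear sequence: 11 steps (steps 1–5, then 12–17; the branch through steps 7–11 and 12–17 is equally long; step 6 is a one-step side branch).

Steps most likely to fail

1. Step 13 (key step). The alkylsamarium may be protonated or react between molecules before the large ring closes. Single-electron reduction of the α-silyloxy ketone may expel the silyloxy group, and facial selectivity may erode if samarium coordinates O3. Fallback: the order of the two carbon–carbon bond formations is reversed, so that the hindered C4–C5 bond is made between fragments and the ring is closed at C12–C13 by palladium catalysis. It sets out from 15 and 7. Appel iodination of 15 gives the homopropargylic iodide F1. Iodine–lithium exchange, transmetalation with CeCl3 and addition of the organocerium reagent (2.2 equiv, one consumed by the free hydroxyl) to ketone 7 under Felkin–Anh control should give the C4 tertiary alcohol F2. Hydrozirconation–iodination of its alkyne gives the (E)-alkenyl iodide F3, and Appel iodination of the primary C13 alcohol gives the diiodide F4. Zinc insertion into the sp3 C–I bond and intramolecular Negishi coupling at high dilution then returns to 22.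

2. Step 16. The equilibrium may not lie far enough on the side of the (15S) epimer, or epimerisation may be slow relative to acyl migration towards the C4 hydroxyl. Fallback: C15 is fixed at the outset by enzymatic discrimination instead of late equilibration. It sets out from 4. Lipase-catalysed acetylation (Burkholderia cepacia lipase, vinyl acetate, t-BuOMe) of the primary hydroxyl distinguishes the two epimers at the methyl-branched carbon. The primary acetate of the (15S)-configured epimer F5 is separated (should the enzyme prefer the other epimer, the unreacted diol is the required material) and methanolysed (K2CO3, MeOH). This comes back to 4 as a single epimer, which is carried through unchanged so that step 15 delivers 26 directly.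

3. Step 10. Zirconium may add to both alkyne carbons (insufficient regioselectivity), and the excess hydride reagent needed for equilibration may attack the methylidene group. Fallback: the trisubstituted alkene is assembled without alkyne hydrometalation. It sets out from 10. Addition of [2-(1,3-dioxolan-2-yl)ethyl]magnesium bromide at −78 °C gives the hydroxy ketone acetal F6, and Cp2TiMe2 methylenation gives the methylidene acetal F7. Appel iodination gives the iodide F8, mild acetal hydrolysis (PPTS, aqueous acetone) gives the aldehyde F9, and CBr4/PPh3 gives the 1,1-dibromoalkene F10. Palladium-catalysed coupling with alkylzinc 19 should occur selectively at the C–Br bond trans to the chain to give the bromoalkene F11. A second Negishi coupling with MeZnCl (Pd(t-Bu3P)2), with retention, comes back to 20.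

Further compounds
F1 | step 13 | tert-butyl{[(3S)-1-iodo-4-methylidenenon-7-yn-3-yl]oxy}dimethylsilane | CC#CCCC(=C)[C@@H](O[Si](C)(C)C(C)(C)C)CCI
F2 | step 13 | (1R,3R,4S,7S)-3,7,16-tris(tert-butyldimethylsilyloxy)-12,13-secocembr-8(19)-en-11-yne-4,13-diol | C[C@](O)(CC[C@H](O[Si](C)(C)C(C)(C)C)C(=C)CCC#CC)[C@H](O[Si](C)(C)C(C)(C)C)C[C@@H](CCO)C(C)CO[Si](C)(C)C(C)(C)C
F3 | step 13 | (1R,3R,4S,7S,11E)-12-iodo-3,7,16-tris(tert-butyldimethylsilyloxy)-12,13-secocembra-8(19),11-diene-4,13-diol | C[C@](O)(CC[C@H](O[Si](C)(C)C(C)(C)C)C(=C)CC/C=C(\C)I)[C@H](O[Si](C)(C)C(C)(C)C)C[C@@H](CCO)C(C)CO[Si](C)(C)C(C)(C)C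
F4 | step 13 | (1S,3R,4S,7S,11E)-12,13-diiodo-3,7,16-tris(tert-butyldimethylsilyloxy)-12,13-secocembra-8(19),11-dien-4-ol | C[C@](O)(CC[C@H](O[Si](C)(C)C(C)(C)C)C(=C)CC/C=C(\C)I)[C@H](O[Si](C)(C)C(C)(C)C)C[C@@H](CCI)C(C)CO[Si](C)(C)C(C)(C)C
F5 | step 16 | (2S)-2-[(1R,5R)-5-hydroxy-4-methylcyclohex-3-en-1-yl]propyl acetate | O[C@H]1C(C)=CC[C@@H]([C@H](C)COC(C)=O)C1
F6 | step 10 | (3S)-3-(tert-butyldimethylsilyloxy)-6-(1,3-dioxolan-2-yl)-1-hydroxyhexan-4-one | O=C(CCC1OCCO1)[C@@H](O[Si](C)(C)C(C)(C)C)CCO
F7 | step 10 | (3S)-3-(tert-butyldimethylsilyloxy)-6-(1,3-dioxolan-2-yl)-4-methylidenehexan-1-ol | C=C(CCC1OCCO1)[C@@H](O[Si](C)(C)C(C)(C)C)CCO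
F8 | step 10 | tert-butyl{[(3S)-6-(1,3-dioxolan-2-yl)-1-iodo-4-methylidenehexan-3-yl]oxy}dimethylsilane | C=C(CCC1OCCO1)[C@@H](O[Si](C)(C)C(C)(C)C)CCI
F9 | step 10 | (5S)-5-(tert-butyldimethylsilyloxy)-7-iodo-4-methylideneheptanal | C=C(CCC=O)[C@@H](O[Si](C)(C)C(C)(C)C)CCI
F10 | step 10 | tert-butyl{[(3S)-8,8-dibromo-1-iodo-4-methylideneoct-7-en-3-yl]oxy}dimethylsilane | C=C(CCC=C(Br)Br)[C@@H](O[Si](C)(C)C(C)(C)C)CCI
F11 | step 10 | (1R,3R,7S,11Z)-12-bromo-5-iodo-20-nor-3,7,16-tris(tert-butyldimethylsilyloxy)-4,5-secocembra-8(19),11-dien-4-one (C13 trans to C10) | CC(=O)[C@H](O[Si](C)(C)C(C)(C)C)C[C@@H](CC/C(Br)=C/CCC(=C)[C@@H](O[Si](C)(C)C(C)(C)C)CCI)C(C)CO[Si](C)(C)C(C)(C)C
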